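**Retrosynthetic overview**
1. Germacrane numbering is used: C1 ketone, C2=C3, C4(Me)=C5, C6–O lactone, C7, C8–OTig, C9–OH, C10(Me)–O, C11–C13 lactone arm. The route rests on the 3(2H)-furanone ring O–C3=C2–C1(=O)–C10. Its C1 ketone sits between quaternary C10 and sp2 C2, and its C3–O bond and C2–H are what remains after a C10 hydroxyl adds across a C2≡C3 ynone. Furanone ring and ten-membered carbocycle therefore both reduce to one aldehyde-to-alkyne bond, C1–C2.
2. Late stage: C13–Cl and C11–OH come from HCl opening of the 11,13-spiro-epoxide of the α-methylene lactone. The furanone comes from hydroxy ynone 36 by gold-catalysed 5-endo-dig closure, and the ynone from carbinol 34.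
3. Key disconnection: 34 from iodoalkyne aldehyde 32 by CrCl2/NiCl2 ring closure at C1–C2.
4. 32 comes from bromobutenolide 13 (C2–C7, C11–C13, C15) and aldehyde 22 (C1, C8–C10, C14) by a zinc Barbier reaction at C7–C8. The closed Barbier transition state cannot be relied on for the 8S carbinol, so C8 is reset by oxidation and chelate-controlled reduction. O9 is carried as a PMB ether and O10 as a TES ether, so that only O10 is free when the furanone closes.
5. Ring order: γ-lactone (step 5), ten-membered carbocycle (step 19), furanone (step 22). The oxirane made in step 23 is opened again in step 24.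

Key step: step 19

Assumption: (S,S)-ProPhenol is taken to give the 6R carbinol in step 4; if the sense of induction is the reverse, the (R,R) ligand is used and nothing else changes.

**Fragment A (C2–C7, C11–C13)**

Step 1
Reactants: 1 but-2-yn-1-ol
Product: 3 (Z)-3-iodobut-2-en-1-ol, via cyclic alkenylaluminate 2 (not isolated)
Conditions: NaAlH2(OCH2CH2OMe)2, THF, 0 °C to rt; then I2, THF, −78 °C
Reagents that add atoms: iodine, II
Why: Hydroxyl-directed trans-hydroalumination of the propargylic alcohol places aluminium on the future C4 inside a five-membered chelate, and iodinolysis with retention gives the Z-iodide that fixes the C4=C5 geometry.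

Step 2
Reactants: 3 (Z)-3-iodobut-2-en-1-ol; 4 ethynyltrimethylsilane
Product: 5 (Z)-3-methyl-5-(trimethylsilyl)pent-2-en-4-yn-1-ol
Conditions: PdCl2(PPh3)2 (2 mol %), CuI (4 mol %), Et3N, THF, rt
Reagents that add atoms: none
Why: Sonogashira coupling of an alkenyl iodide forms C3–C4 with retention of the alkene geometry.

Step 3
Reactants: 5 (Z)-3-methyl-5-(trimethylsilyl)pent-2-en-4-yn-1-ol
Product: 6 (Z)-3-methyl-5-(trimethylsilyl)pent-2-en-4-ynal
Conditions: activated MnO2, CH2Cl2, rt, dark
Reagents that add atoms: none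
Why: Allylic alcohol oxidation on MnO2 is neutral and heterogeneous, so the Z-enal should not isomerise.

Step 4
Reactants: 6 (Z)-3-methyl-5-(trimethylsilyl)pent-2-en-4-ynal; 7 methyl propiolate
Product: 9 methyl (4R,5Z)-4-hydroxy-6-methyl-8-(trimethylsilyl)oct-5-ene-2,7-diynoate, via methylzinc acetylide 8 (not isolated)
Conditions: (S,S)-ProPhenol (20 mol %), Me2Zn, toluene, 4 °C
Reagents that add atoms: none
Why: Zinc–ProPhenol catalysed asymmetric alkynylation of an enal forms C6–C7, the dinuclear zinc pocket holding the aldehyde so that the acetylide reaches one face only and sets C6 as R.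

Step 5
Reactants: 9 methyl (4R,5Z)-4-hydroxy-6-methyl-8-(trimethylsilyl)oct-5-ene-2,7-diynoate
Product: 12 (5R)-3-(hydroxymethyl)-5-[(1Z)-2-methyl-4-(trimethylsilyl)but-1-en-3-yn-1-yl]furan-2(5H)-one, via alkenylalane 10 (not isolated), via open-chain diol ester 11 (not isolated)
Conditions: iBu2AlH, HMPA, THF, 0 °C; then CH2O (monomer in THF), −78 to 0 °C; 1 M HCl work-up, rt
Reagents that add atoms: formaldehyde, C=O
Why: Conjugate syn-hydroalumination of the ynoate puts H on C7 and Al on C11, the alkenylalane adds to formaldehyde (vinylalumination) to bring in C13, and because O6 and the ester are cis across C7=C11 the diol ester lactonises on acidic work-up without touching C6.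

Step 6
Reactants: 12 (5R)-3-(hydroxymethyl)butenolide
Product: 13 (5R)-3-(bromomethyl)-5-[(1Z)-2-methyl-4-(trimethylsilyl)but-1-en-3-yn-1-yl]furan-2(5H)-one
Conditions: CBr4, PPh3, CH2Cl2, 0 °C
Reagents that add atoms: tetrabromomethane, BrC(Br)(Br)Br
Why: Appel bromination of the primary allylic alcohol runs under neutral conditions and so spares the acidic, doubly allylic C6–H.

**Fragment B (C1, C8–C10)**

Step 7
Reactants: 14 acrolein; 15 ethyl 2-(triphenyl-λ5-phosphanylidene)propanoate
Product: 16 ethyl (2E)-2-methylpenta-2,4-dienoate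
Conditions: CH2Cl2, 0 °C to rt
Reagents that add atoms: none
Why: Wittig olefination with a stabilised ylide gives the E-trisubstituted C9=C10 alkene.

Step 8
Reactants: 16 ethyl (2E)-2-methylpenta-2,4-dienoate
Product: 17 (2E)-2-methylpenta-2,4-dien-1-ol
Conditions: iBu2AlH, CH2Cl2, −78 °C
Reagents that add atoms: none
Why: Hydride 1,2-reduction of the conjugated ester with iBu2AlH gives the allylic alcohol without touching the diene.

Step 9
Reactants: 17 (2E)-2-methylpenta-2,4-dien-1-ol
Product: 18 [(2R,3R)-3-ethenyl-2-methyloxiran-2-yl]methanol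
Conditions: Ti(OiPr)4 (10 mol %), D-(−)-diethyl tartrate (12 mol %), t-BuOOH, 4 Å MS, CH2Cl2, −20 °C
Reagents that add atoms: tert-butyl hydroperoxide, CC(C)(C)OO
Why: Katsuki–Sharpless asymmetric epoxidation oxidises only the alkene of the allylic alcohol, and the D-(−)-tartrate delivers oxygen to the face that gives the 2R,3R oxirane, which sets C10.

Step 10
Reactants: 18 [(2R,3R)-3-ethenyl-2-methyloxiran-2-yl]methanol
Product: 19 (2R,3S)-3-[(4-methoxybenzyl)oxy]-2-methylpent-4-ene-1,2-diol
Conditions: Ti(OiPr)4 (1.5 equiv) premixed with excess 4-methoxybenzyl alcohol and stripped of iPrOH, CH2Cl2, rt to 40 °C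
Reagents that add atoms: 4-methoxybenzyl alcohol, COc1ccc(CO)cc1
Why: In this titanium-assisted opening of a 2,3-epoxy alcohol the metal binds O1 and the oxirane oxygen and steers the alkoxide to the distal, allylic C9, where SN2 inversion sets C9 while C10 keeps its oxygen and configuration.

Step 11
Reactants: 19 (2R,3S)-3-[(4-methoxybenzyl)oxy]-2-methylpent-4-ene-1,2-diol
Product: 20 (3S,4R)-3-[(4-methoxybenzyl)oxy]-4-methyl-4,5-bis(triethylsilyloxy)pent-1-ene
Conditions: Et3SiOTf, 2,6-lutidine, CH2Cl2, −78 to 0 °C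
Reagents that add atoms: triethylsilyl triflate, CC[Si](CC)(CC)OS(=O)(=O)C(F)(F)F
Why: Silyl triflate silylation is strong enough to cap the tertiary O10 together with the primary O1 in one operation.

Step 12
Reactants: 20 (3S,4R)-3-[(4-methoxybenzyl)oxy]-4-methyl-4,5-bis(triethylsilyloxy)pent-1-ene
Product: 22 (2R,3R)-2-[(4-methoxybenzyl)oxy]-3-methyl-3,4-bis(triethylsilyloxy)butanal, via secondary ozonide 21 (not isolated)
Conditions: O3, CH2Cl2, −78 °C (dye end point); then PPh3, −78 °C to rt
Reagents that add atoms: ozone, [O-][O+]=O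
Why: Ozonolysis with reductive work-up cleaves the only alkene under non-aqueous, neutral conditions, so the C8 aldehyde is released without epimerising C9.

**Union and elaboration**

Step 13
Reactants: 13 (5R)-3-(bromomethyl)butenolide; 22 aldehyde of fragment B
Product: 24 Barbier adduct (6R,7R,9S,10R; both C8 epimers), via allylzinc bromide 23 (not isolated)
Conditions: Zn, THF/sat. aq NH4Cl, 0 °C to rt
Reagents that add atoms: none
Why: In this zinc Barbier allylation the allylzinc reacts at its γ-carbon C7 (SE2′), which moves the alkene to the exocyclic C11=C13 position; the aldehyde approaches the ring face opposite the C6 side chain and sets 7R (6,7-trans), while C8, for which the closed chair favours the unwanted 8R epimer, is erased in step 14.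

Step 14
Reactants: 24 Barbier adduct
Product: 25 C8 ketone (6R,7S,9R,10R)
Conditions: Dess–Martin periodinane, NaHCO3, CH2Cl2, 0 °C
Reagents that add atoms: none
Why: Buffered Dess–Martin oxidation converges both C8 epimers on one ketone under conditions too mild to move the exocyclic alkene or to expel O6 or O10.

Step 15
Reactants: 25 C8 ketone
Product: 26 8S alcohol (6R,7R,8S,9S,10R)
Conditions: Zn(BH4)2, Et2O, −78 to −20 °C
Reagents that add atoms: none
Why: In this Cram-chelate reduction zinc bridges the C8 carbonyl and the PMB-bearing O9, and hydride enters from the face away from quaternary C10 to give the 8,9-anti diol pattern (8S) without conjugate reduction of the lactone.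

Step 16
Reactants: 26 8S alcohol; 27 tiglic acid
Product: 29 C8 tiglate (6R,7S,8S,9S,10R), via mixed tiglic 2,4,6-trichlorobenzoic anhydride 28 (not isolated)
Conditions: 27, 2,4,6-trichlorobenzoyl chloride, Et3N, toluene, rt; then 26, DMAP, rt to 40 °C
Reagents that add atoms: none
Why: Yamaguchi esterification acylates the hindered secondary O8, the only free hydroxyl, with retention at C8 and without loss of the E geometry of the acid.

Step 17
Reactants: 29 C8 tiglate
Product: 30 iodoalkyne (C2–I)
Conditions: N-iodosuccinimide, AgNO3 (20 mol %), DMF, rt, dark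
Reagents that add atoms: N-iodosuccinimide, O=C1CCC(=O)N1I
Why: Silver-catalysed ipso-iododesilylation exchanges the alkynyl C–Si bond for C–I directly and leaves the O-silyl ethers alone.

Step 18
Reactants: 30 iodoalkyne
Product: 32 iodoenyne lactone aldehyde (6R,7S,8S,9S,10S), via alkoxydimethylsulfonium chloride 31 (not isolated)
Conditions: (COCl)2, DMSO, CH2Cl2, −78 to −40 °C; then Et3N, to 0 °C
Reagents that add atoms: none
Why: Under Swern conditions a primary triethylsilyl ether is cleaved by the activated sulfoxide and oxidised in the same flask, whereas the hindered tertiary O10 silyl ether does not react.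

Step 19
Reactants: 32 iodoenyne lactone aldehyde
Product: 34 ten-membered Z-enynol (both C1 epimers), via alkynylchromium dichloride 33 (not isolated)
Conditions: CrCl2 (8 equiv), NiCl2 (1 mol % of the chromium salt), degassed THF, syringe-pump addition to about 1 mM, rt
Reagents that add atoms: none
Why: Two equivalents of CrCl2 (divalent chromium) reduce the C2–I bond, the trace of NiCl2 (divalent nickel, reduced in the flask to low-valent nickel) speeding the insertion and passing the alkynyl group to chromium, so that alkynylchromium dichloride 33 (trivalent chromium) forms and adds to the C1 aldehyde bound at its Lewis-acidic metal. The closest known reaction type is the Nozaki–Hiyama–Kishi macrocyclisation of iodoalkyne aldehydes that closes ten-membered enediyne carbocycles. The one ring formed is the carbocycle C1–C10, closed in a 10-exo-trig mode at the carbonyl carbon with the C2≡C3 alkyne and the Z C4=C5 alkene inside the ring; the Z alkene and the trans-substituted lactone turn the chain ends toward each other, and slow addition at high dilution holds back dimers. The new C1 carbinol centre is at most biased by a Felkin–Anh approach past the C10 silyl ether and needs no control, because step 20 removes it. Only chemoselectivity is required: divalent chromium inserts into the C(sp)–I bond but leaves the tiglate, the α-methylene lactone, the PMB ether and the silyl ether alone, organochromium reagents add 1,2 and are barely basic, and the aldehyde cannot enolise because C10 is quaternary.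

Step 20
Reactants: 34 ten-membered Z-enynol
Product: 35 cyclic ynone
Conditions: Dess–Martin periodinane, NaHCO3, CH2Cl2, 0 °C
Reagents that add atoms: none
Why: Dess–Martin oxidation of the propargylic alcohol merges both C1 epimers into the C1 ketone.

Step 21
Reactants: 35 cyclic ynone
Product: 36 C10 hydroxy ynone
Conditions: HF·pyridine, pyridine, THF, 0 °C
Reagents that add atoms: none
Why: Fluoride-mediated desilylation frees O10 only, since O9 stays a PMB ether and so cannot compete later by six-membered ring closure onto C3.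

Step 22
Reactants: 36 C10 hydroxy ynone
Product: 37 furanone (O9 PMB ether, α-methylene lactone)
Conditions: AuCl3 (5 mol %), CH2Cl2, rt
Reagents that add atoms: none
Why: Gold-catalysed cycloisomerisation of an α′-hydroxy ynone activates C2≡C3 for 5-endo-dig attack of O10 at the β-carbon C3, protodeauration gives the 3(2H)-furanone, and release of the bent alkyne's strain drives the closure.

Step 23
Reactants: 37 furanone
Product: 38 (11R)-11,13-spiro-epoxide
Conditions: t-BuOOH, n-BuLi, THF, −78 to −20 °C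
Reagents that add atoms: tert-butyl hydroperoxide, CC(C)(C)OO
Why: In this nucleophilic (Weitz–Scheffer type) epoxidation the peroxide anion adds fastest to the unsubstituted C13 terminus of the α-methylene lactone, and the enolate closes the C11–O bond on the face carrying H7, opposite the C8 branch, which sets C11.

Step 24
Reactants: 38 (11R)-11,13-spiro-epoxide
Product: 39 (11S)-chlorohydrin O9 PMB ether
Conditions: HCl (4 M in dioxane), CH2Cl2, 0 °C
Reagents that add atoms: hydrogen chloride, Cl
Why: Acid-promoted opening of the glycidic lactone takes chloride at primary C13, because positive charge next to the carbonyl at C11 is disfavoured, so the C11–O bond and its configuration are kept.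

Step 25
Reactants: 39 (11S)-chlorohydrin O9 PMB ether
Product: 40 target CNP0272644.2 (6R,7S,8S,9S,10S,11S)
Conditions: DDQ, CH2Cl2/pH 7 buffer, 0 °C
Reagents that add atoms: none
Why: Oxidative PMB cleavage by hydride abstraction at the electron-rich benzyl position frees O9 under neutral conditions that do not provoke tiglate migration or loss of HCl.

**Compound list**
1 | but-2-yn-1-ol | CC#CCO | starting material
2 | sodium 2,2-bis(2-methoxyethoxy)-3-methyl-2,5-dihydro-1,2-oxaluminol-2-uide (cyclic alkenylaluminate) | CC1=CCO[Al-]1(OCCOC)OCCOC.[Na+] | intermediate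
3 | (Z)-3-iodobut-2-en-1-ol | C/C(I)=C/CO | intermediate
4 | ethynyltrimethylsilane | C[Si](C)(C)C#C | starting material
5 | (Z)-3-methyl-5-(trimethylsilyl)pent-2-en-4-yn-1-ol | C/C(C#C[Si](C)(C)C)=C/CO | intermediate
6 | (Z)-3-methyl-5-(trimethylsilyl)pent-2-en-4-ynal | C/C(C#C[Si](C)(C)C)=C/C=O | intermediate
7 | methyl propiolate | C#CC(=O)OC | starting material
8 | methyl 3-(methylzincio)propiolate | C[Zn]C#CC(=O)OC | intermediate
9 | methyl (4R,5Z)-4-hydroxy-6-methyl-8-(trimethylsilyl)oct-5-ene-2,7-diynoate | COC(=O)C#C[C@@H](/C=C(/C)C#C[Si](C)(C)C)O | intermediate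
10 | C11-diisobutylalumino enoate, O6 diisobutylaluminium alkoxide (ester cis to C6) | COC(=O)/C([Al](CC(C)C)CC(C)C)=C\[C@@H](/C=C(/C)C#C[Si](C)(C)C)O[Al](CC(C)C)CC(C)C | intermediate
11 | methyl (2Z,4R,5Z)-4-hydroxy-2-(hydroxymethyl)-6-methyl-8-(trimethylsilyl)octa-2,5-dien-7-ynoate | COC(=O)/C(CO)=C\[C@@H](/C=C(/C)C#C[Si](C)(C)C)O | intermediate
12 | (5R)-3-(hydroxymethyl)-5-[(1Z)-2-methyl-4-(trimethylsilyl)but-1-en-3-yn-1-yl]furan-2(5H)-one | OCC1=C[C@@H](/C=C(/C)C#C[Si](C)(C)C)OC1=O | intermediate
13 | (5R)-3-(bromomethyl)-5-[(1Z)-2-methyl-4-(trimethylsilyl)but-1-en-3-yn-1-yl]furan-2(5H)-one | BrCC1=C[C@@H](/C=C(/C)C#C[Si](C)(C)C)OC1=O | intermediate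
14 | acrolein | C=CC=O | starting material
15 | ethyl 2-(triphenyl-λ5-phosphanylidene)propanoate | CCOC(=O)C(C)=P(c1ccccc1)(c1ccccc1)c1ccccc1 | starting material
16 | ethyl (2E)-2-methylpenta-2,4-dienoate | C=C/C=C(\C)C(=O)OCC | intermediate
17 | (2E)-2-methylpenta-2,4-dien-1-ol | C=C/C=C(\C)CO | intermediate
18 | [(2R,3R)-3-ethenyl-2-methyloxiran-2-yl]methanol | OC[C@@]1(C)O[C@@H]1C=C | intermediate
19 | (2R,3S)-3-[(4-methoxybenzyl)oxy]-2-methylpent-4-ene-1,2-diol | OC[C@@](C)(O)[C@@H](OCc1ccc(OC)cc1)C=C | intermediate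
20 | (3S,4R)-3-[(4-methoxybenzyl)oxy]-4-methyl-4,5-bis(triethylsilyloxy)pent-1-ene | CC[Si](CC)(CC)OC[C@@](C)(O[Si](CC)(CC)CC)[C@@H](OCc1ccc(OC)cc1)C=C | intermediate
21 | secondary ozonide (1,2,4-trioxolane) of 20 | CC[Si](CC)(CC)OC[C@@](C)(O[Si](CC)(CC)CC)[C@@H](OCc1ccc(OC)cc1)C1OCOO1 | intermediate
22 | (2R,3R)-2-[(4-methoxybenzyl)oxy]-3-methyl-3,4-bis(triethylsilyloxy)butanal | CC[Si](CC)(CC)OC[C@@](C)(O[Si](CC)(CC)CC)[C@@H](OCc1ccc(OC)cc1)C=O | intermediate
23 | allylzinc bromide from 13 | Br[Zn]CC1=C[C@@H](/C=C(/C)C#C[Si](C)(C)C)OC1=O | intermediate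
24 | Barbier adduct: 6,7-trans α-methylene-γ-lactone with C8 carbinol (6R,7R,9S,10R; C8 epimers) | CC[Si](CC)(CC)OC[C@@](C)(O[Si](CC)(CC)CC)[C@@H](OCc1ccc(OC)cc1)C(O)[C@@H]1[C@@H](/C=C(/C)C#C[Si](C)(C)C)OC(=O)C1=C | intermediate
25 | C8 ketone (6R,7S,9R,10R) | CC[Si](CC)(CC)OC[C@@](C)(O[Si](CC)(CC)CC)[C@@H](OCc1ccc(OC)cc1)C(=O)[C@@H]1[C@@H](/C=C(/C)C#C[Si](C)(C)C)OC(=O)C1=C | intermediate
26 | 8S alcohol (6R,7R,8S,9S,10R) | CC[Si](CC)(CC)OC[C@@](C)(O[Si](CC)(CC)CC)[C@@H](OCc1ccc(OC)cc1)[C@@H](O)[C@@H]1[C@@H](/C=C(/C)C#C[Si](C)(C)C)OC(=O)C1=C | intermediate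
27 | tiglic acid | C/C=C(\C)C(=O)O | starting material
28 | mixed tiglic 2,4,6-trichlorobenzoic anhydride | C/C=C(\C)C(=O)OC(=O)c1c(Cl)cc(Cl)cc1Cl | intermediate
29 | C8 tiglate, C2 trimethylsilyl alkyne, C1 and O10 TES ethers, O9 PMB ether (6R,7S,8S,9S,10R) | CC[Si](CC)(CC)OC[C@@](C)(O[Si](CC)(CC)CC)[C@@H](OCc1ccc(OC)cc1)[C@@H](OC(=O)/C(C)=C/C)[C@@H]1[C@@H](/C=C(/C)C#C[Si](C)(C)C)OC(=O)C1=C | intermediate
30 | iodoalkyne corresponding to 29 | CC[Si](CC)(CC)OC[C@@](C)(O[Si](CC)(CC)CC)[C@@H](OCc1ccc(OC)cc1)[C@@H](OC(=O)/C(C)=C/C)[C@@H]1[C@@H](/C=C(/C)C#CI)OC(=O)C1=C | intermediate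
31 | C1 alkoxydimethylsulfonium chloride | C[S+](C)OC[C@@](C)(O[Si](CC)(CC)CC)[C@@H](OCc1ccc(OC)cc1)[C@@H](OC(=O)/C(C)=C/C)[C@@H]1[C@@H](/C=C(/C)C#CI)OC(=O)C1=C.[Cl-] | intermediate
32 | iodoenyne lactone aldehyde, key-step precursor (6R,7S,8S,9S,10S) | O=C[C@@](C)(O[Si](CC)(CC)CC)[C@@H](OCc1ccc(OC)cc1)[C@@H](OC(=O)/C(C)=C/C)[C@@H]1[C@@H](/C=C(/C)C#CI)OC(=O)C1=C | intermediate
33 | alkynylchromium dichloride from 32 | O=C[C@@](C)(O[Si](CC)(CC)CC)[C@@H](OCc1ccc(OC)cc1)[C@@H](OC(=O)/C(C)=C/C)[C@@H]1[C@@H](/C=C(/C)C#C[Cr](Cl)Cl)OC(=O)C1=C | intermediate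
34 | ten-membered Z-enynol, key-step product (C6–C10 as in 32; C1 epimers) | C/C=C(\C)C(=O)O[C@H]1[C@@H]2[C@@H](/C=C(/C)C#CC(O)[C@@](C)(O[Si](CC)(CC)CC)[C@H]1OCc3ccc(OC)cc3)OC(=O)C2=C | intermediate
35 | cyclic ynone (C1 ketone, O10 TES ether) | C/C=C(\C)C(=O)O[C@H]1[C@@H]2[C@@H](/C=C(/C)C#CC(=O)[C@@](C)(O[Si](CC)(CC)CC)[C@H]1OCc3ccc(OC)cc3)OC(=O)C2=C | intermediate
36 | C10 hydroxy ynone | C/C=C(\C)C(=O)O[C@H]1[C@@H]2[C@@H](/C=C(/C)C#CC(=O)[C@@](C)(O)[C@H]1OCc3ccc(OC)cc3)OC(=O)C2=C | intermediate
37 | furanone with α-methylene lactone, O9 PMB ether (6R,7S,8S,9S,10S) | C/C=C(\C)C(=O)O[C@H]1[C@@H]2[C@@H](/C=C(/C)C3=CC(=O)[C@@](C)(O3)[C@H]1OCc4ccc(OC)cc4)OC(=O)C2=C | intermediate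
38 | (11R)-11,13-spiro-epoxide of 37 | C/C=C(\C)C(=O)O[C@H]1[C@@H]2[C@@H](/C=C(/C)C3=CC(=O)[C@@](C)(O3)[C@H]1OCc4ccc(OC)cc4)OC(=O)[C@]25CO5 | intermediate
39 | (11S)-11-hydroxy-13-chloro lactone, O9 PMB ether | C/C=C(\C)C(=O)O[C@H]1[C@@H]2[C@@H](/C=C(/C)C3=CC(=O)[C@@](C)(O3)[C@H]1OCc4ccc(OC)cc4)OC(=O)[C@]2(O)CCl | intermediate
40 | CNP0272644.2 (6R,7S,8S,9S,10S,11S) | C/C=C(\C)C(=O)O[C@H]1[C@@H]2[C@@H](/C=C(/C)C3=CC(=O)[C@@](C)(O3)[C@H]1O)OC(=O)[C@]2(O)CCl | target

**Step count**
- Total step count: 25.
- Longest linear sequence: 19 steps (steps 1–6 then 13–25; steps 7–12 then 13–25 are equally long).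

**Steps most likely to fail**

Step 19.
- What may go wrong: intermolecular addition (oligomers) or simple protonation of the alkynylchromium may outrun closure of the strained ring.
- Fallback: it sets out from 29 and replaces reductive metalation of a C–I bond by soft deprotonation of a terminal alkyne.
- Catalytic AgNO3 in aqueous acetone removes the C-silyl group to give the terminal alkyne F1.
- The Swern protocol of step 18 then gives the alkynal F2.
- Zn(OTf)2 and Et3N in toluene at high dilution generate a zinc acetylide that adds to the C1 aldehyde.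
- The route is rejoined at 34.

Step 15 (with the ketone of step 14).
- What may go wrong: hydride delivery may show poor facial selectivity if the zinc chelate does not form, or the exocyclic alkene may drift into conjugation at the ketone stage.
- Fallback: it sets out from 24 and drops the redox detour in favour of substitution with inversion.
- The C8 epimers of 24 are separated. The 8S epimer is 26 and enters step 16.
- The 8R alcohol F3 is esterified with 27 under Mitsunobu conditions (PPh3, diisopropyl azodicarboxylate, toluene) with inversion at C8.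
- The route is rejoined at 29.

Step 23.
- What may go wrong: peroxide addition to the furanone dienone may compete, or oxygen may be delivered to the wrong lactone face.
- Fallback: it sets out from 34 and installs the oxirane before any dienone or ynone exists, when the tiglate is the only other acceptor.
- t-BuOOH/n-BuLi converts 34 into the epoxy enynol F4.
- Dess–Martin oxidation gives the epoxy ynone F5.
- Buffered HF·pyridine frees O10 to give the epoxy hydroxy ynone F6.
- AuCl3 closes the furanone, and the route is rejoined at 38.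

**Further compounds**
F1 | step 19 | terminal alkyne corresponding to 29 | CC[Si](CC)(CC)OC[C@@](C)(O[Si](CC)(CC)CC)[C@@H](OCc1ccc(OC)cc1)[C@@H](OC(=O)/C(C)=C/C)[C@@H]1[C@@H](/C=C(/C)C#C)OC(=O)C1=C
F2 | step 19 | terminal alkynal (C1 aldehyde, C2–H) | O=C[C@@](C)(O[Si](CC)(CC)CC)[C@@H](OCc1ccc(OC)cc1)[C@@H](OC(=O)/C(C)=C/C)[C@@H]1[C@@H](/C=C(/C)C#C)OC(=O)C1=C
F3 | step 15 | 8R alcohol (6R,7R,8R,9S,10R) | CC[Si](CC)(CC)OC[C@@](C)(O[Si](CC)(CC)CC)[C@@H](OCc1ccc(OC)cc1)[C@H](O)[C@@H]1[C@@H](/C=C(/C)C#C[Si](C)(C)C)OC(=O)C1=C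
F4 | step 23 | (11R)-11,13-epoxide of enynol 34 | C/C=C(\C)C(=O)O[C@H]1[C@@H]2[C@@H](/C=C(/C)C#CC(O)[C@@](C)(O[Si](CC)(CC)CC)[C@H]1OCc3ccc(OC)cc3)OC(=O)[C@]24CO4
F5 | step 23 | (11R)-11,13-epoxy ynone, O10 TES ether | C/C=C(\C)C(=O)O[C@H]1[C@@H]2[C@@H](/C=C(/C)C#CC(=O)[C@@](C)(O[Si](CC)(CC)CC)[C@H]1OCc3ccc(OC)cc3)OC(=O)[C@]24CO4
F6 | step 23 | (11R)-11,13-epoxy C10 hydroxy ynone | C/C=C(\C)C(=O)O[C@H]1[C@@H]2[C@@H](/C=C(/C)C#CC(=O)[C@@](C)(O)[C@H]1OCc3ccc(OC)cc3)OC(=O)[C@]24CO4
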